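**Plan**

1. Retrosynthesis: the C(sp3)–C(sp2) bond between the two-carbon arm on the decalin and the trisubstituted alkene is cut first (Negishi coupling of fragment A, a monocyclic (E)-alkenyl iodide, with fragment B, a decalin alkyl iodide). In the monocycle the two ring bonds C(=CH2)–CH2 and CH2–C(CH3)2 are then cut, which excises a C3 unit.
2. Enabling feature: in the six-membered monocycle the quaternary C(CH3)2 carbon and the =CH2-bearing carbon both sit on the stereogenic CH. With the latter at the C=O level they are the isopropyl methine and the formyl carbon of an α-substituted isovaleraldehyde, two hydridic C–H bonds that one hydrogen-atom-transfer photocatalyst can open in turn.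
3. Fragment A, forward: Evans alkylation, then aldehyde 9, then a photocatalytic double C–H [3+3] annulation with 2,3-bis(phenylsulfonyl)propene that closes the monocycle as a sulfonyl cyclohexanone. Methylenation, desulfonylation and chain extension (ester, alcohol, iodide, alkyne, (E)-iodoalkene) follow.
4. Fragment B, forward: rings A and B of the decalin come preformed from (+)-sclareolide; acid opens the lactone and places the tetrasubstituted alkene; reduction and iodination follow; the Negishi coupling joins A and B last.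
5. Stereochemistry: the monocycle CH comes from the auxiliary-controlled alkylation and is never a reactive site afterwards; both decalin stereocenters come from sclareolide; the (E)-alkene comes from syn-carboalumination of a terminal alkyne.

Key step: step 5

Remark: 12 and 13 are carried as mixtures of epimers at the sulfonyl-bearing carbon; this centre is removed in step 7.

**Route**

Step 1
Reactants: 1 (4S)-4-benzyl-1,3-oxazolidin-2-one; 2 3-methylbutanoyl chloride
Product: 4 (4S)-4-benzyl-3-(3-methylbutanoyl)-1,3-oxazolidin-2-one, via lithium oxazolidinide 3 (not isolated)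
Conditions: n-BuLi, THF, −78 °C; then 2, −78 °C to 0 °C
Reagents that add atoms: none
Why: N-acylation of the lithiated oxazolidinone by an acid chloride is the standard entry to Evans imides and creates no stereocenter.

Step 2
Reactants: 4 N-isovaleryl imide; 5 tert-butyl bromoacetate
Product: 7 tert-butyl (3S)-3-{[(4S)-4-benzyl-2-oxo-1,3-oxazolidin-3-yl]carbonyl}-4-methylpentanoate, via sodium enolate 6 (not isolated)
Conditions: NaN(SiMe3)2, THF, −78 °C; then 5, −78 °C to −40 °C
Reagents that add atoms: none
Why: Evans alkylation, in which the chelated Z-enolate is alkylated on the face opposite the benzyl group, should set the (3S) centre that becomes the ring CH of the monocycle.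

Step 3
Reactants: 7 alkylated imide
Product: 8 tert-butyl (3S)-3-(hydroxymethyl)-4-methylpentanoate
Conditions: LiBH4, MeOH (1 equiv), THF, 0 °C
Reagents that add atoms: none
Why: reductive cleavage of the imide by LiBH4 should give the primary alcohol and return the auxiliary while the tert-butyl ester and the stereocenter are left alone.

Step 4
Reactants: 8 hydroxy ester
Product: 9 tert-butyl (3S)-3-formyl-4-methylpentanoate
Conditions: Dess–Martin periodinane, CH2Cl2, 0 °C to rt; used at once
Reagents that add atoms: none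
Why: Dess–Martin oxidation is non-basic, so the α-stereocenter of the aldehyde should survive.

Step 5
Reactants: 9 aldehyde; 10 2,3-bis(phenylsulfonyl)prop-1-ene
Product: 12 tert-butyl 2-[(1S)-2,2-dimethyl-6-oxo-4-(phenylsulfonyl)cyclohexyl]acetate, via allyl ketone 11 (not isolated)
Conditions: (n-Bu4N)4[W10O32] (4 mol %), 10 (1.1 equiv), degassed MeCN, 390 nm LEDs, 0 °C; 9 added slowly
Reagents that add atoms: none
Why: Proposed new method: the excited decatungstate anion abstracts the formyl hydrogen of 9, the acyl radical adds to the CH2= terminus of 10 and the adduct expels PhSO2• to give the 2-(phenylsulfonyl)allyl ketone 11 (new C(=O)–CH2 bond); a second hydrogen abstraction at the isopropyl methine then gives a tertiary radical that adds to the terminal carbon of the vinyl sulfone (new CH2–C(CH3)2 bond), and the α-sulfonyl radical takes hydrogen back from the reduced catalyst. The closest known reaction types are decatungstate-photocatalysed hydroacylation and C(sp3)–H alkylation of vinyl sulfones and radical SH2' allylation of C–H bonds with 2-(phenylsulfonyl)allyl sulfones; only their combination into one annulation is new. The six-membered ring closes in the 6-endo-trig mode, because the sulfonyl group makes the terminal alkene carbon the electrophilic site and stabilises the radical at the internal carbon, whereas 5-exo attack would have to occur at the substituted carbon. The only new stereocenter is the sulfonyl-bearing carbon, which is not controlled and is erased in step 7, while the existing stereocenter sits between the two radical sites but is never one itself. The step needs site-selective hydrogen abstraction, which the hydridic formyl and tertiary C–H bonds should secure over the C–H bonds deactivated by carbonyl, ester and sulfonyl groups. It also needs ring closure to beat a second intermolecular addition, which slow addition of 9 and only a slight excess of 10 should secure, and cooling slows loss of CO from the acyl radical.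

Step 6
Reactants: 12 sulfonyl cyclohexanone
Product: 13 tert-butyl 2-[(1S)-2,2-dimethyl-6-methylidene-4-(phenylsulfonyl)cyclohexyl]acetate
Conditions: Zn, CH2Br2, TiCl4, THF (reagent pre-formed at 0–5 °C); then 12, CH2Cl2, 0 °C to rt
Reagents that add atoms: dibromomethane, BrCBr
Why: Takai–Lombardo methylenation uses a non-basic zinc–titanium methylene reagent, so the hindered ketone should be converted without epimerisation at the α-carbon or β-elimination of the sulfonyl group.

Step 7
Reactants: 13 methylidene sulfone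
Product: 14 tert-butyl 2-[(1S)-2,2-dimethyl-6-methylidenecyclohexyl]acetate
Conditions: 6% Na/Hg, Na2HPO4, MeOH–THF, −20 °C
Reagents that add atoms: none
Why: reductive desulfonylation by electron transfer should cleave the secondary alkyl C–SO2Ph bond while the isolated 1,1-disubstituted alkene and the tert-butyl ester are not reduced under buffered conditions.

Step 8
Reactants: 14 ester
Product: 15 2-[(1S)-2,2-dimethyl-6-methylidenecyclohexyl]ethan-1-ol
Conditions: LiAlH4, Et2O, 0 °C to rt
Reagents that add atoms: none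
Why: hydride reduction of the ester to the primary alcohol leaves the unactivated alkene untouched.

Step 9
Reactants: 15 alcohol
Product: 16 (2S)-2-(2-iodoethyl)-1,1-dimethyl-3-methylidenecyclohexane
Conditions: I2, PPh3, imidazole, CH2Cl2, 0 °C
Reagents that add atoms: iodine, II
Why: Appel-type iodination of the unhindered primary alcohol runs under nearly neutral conditions that should not isomerise the exocyclic alkene.

Step 10
Reactants: 16 iodide
Product: 17 (2S)-2-(but-3-yn-1-yl)-1,1-dimethyl-3-methylidenecyclohexane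
Conditions: LiC≡CH·H2NCH2CH2NH2, DMSO, rt
Reagents that add atoms: lithium acetylide–ethylenediamine complex, [Li]C#C.NCCN
Why: SN2 alkylation of lithium acetylide by a primary iodide in DMSO should give the terminal alkyne.

Step 11
Reactants: 17 alkyne
Product: 19 (2S)-2-[(3E)-4-iodo-3-methylbut-3-en-1-yl]-1,1-dimethyl-3-methylidenecyclohexane, via alkenylalane 18 (not isolated)
Conditions: AlMe3, Cp2ZrCl2 (25 mol %), CH2Cl2, 0 °C to rt; then I2, THF, −30 °C
Reagents that add atoms: trimethylaluminium, C[Al](C)C; iodine, II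
Why: zirconium-catalysed syn-carboalumination (Negishi) places methyl on the internal and aluminium on the terminal alkyne carbon, so iodinolysis with retention should give the (E)-iodoalkene while the 1,1-disubstituted alkene does not react.

Step 12
Reactants: 20 (+)-sclareolide
Product: 21 methyl 2-[(4aS,8aS)-2,5,5,8a-tetramethyl-3,4,4a,5,6,7,8,8a-octahydronaphthalen-1-yl]acetate
Conditions: conc. H2SO4, MeOH, reflux; chromatography on AgNO3-impregnated silica
Reagents that add atoms: methanol, CO
Why: acid-mediated opening of the lactone at its tertiary C–O bond, E1 elimination under equilibrating conditions toward the tetrasubstituted alkene and Fischer esterification should give the β,γ-unsaturated ester with both ring-fusion stereocenters untouched.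

Step 13
Reactants: 21 methyl ester
Product: 22 2-[(4aS,8aS)-2,5,5,8a-tetramethyl-3,4,4a,5,6,7,8,8a-octahydronaphthalen-1-yl]ethan-1-ol
Conditions: LiAlH4, Et2O, 0 °C
Reagents that add atoms: none
Why: hydride reduction of the ester gives the homoallylic primary alcohol without touching the tetrasubstituted alkene.

Step 14
Reactants: 22 alcohol
Product: 23 (4aS,8aS)-1-(2-iodoethyl)-2,5,5,8a-tetramethyl-3,4,4a,5,6,7,8,8a-octahydronaphthalene
Conditions: I2, PPh3, imidazole, CH2Cl2, 0 °C
Reagents that add atoms: iodine, II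
Why: Appel-type iodination converts the primary alcohol into the iodide needed for zinc insertion.

Step 15
Reactants: 23 decalin iodide; 19 alkenyl iodide
Product: 25 (4aS,8aS)-1-{(3E)-6-[(1S)-2,2-dimethyl-6-methylidenecyclohexyl]-4-methylhex-3-en-1-yl}-2,5,5,8a-tetramethyl-3,4,4a,5,6,7,8,8a-octahydronaphthalene, via alkylzinc iodide 24 (not isolated)
Conditions: Zn dust, LiCl, THF, 40 °C; then 19, Pd(PPh3)4 (5 mol %), THF, rt to 40 °C
Reagents that add atoms: none
Why: Negishi coupling of a primary alkylzinc iodide with an alkenyl iodide proceeds with retention of alkene geometry and should tolerate the three unactivated alkenes, so no stereocenter is touched.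

**Compound list**

1 | (4S)-4-benzyl-1,3-oxazolidin-2-one | O=C1N[C@@H](Cc2ccccc2)CO1 | starting material
2 | 3-methylbutanoyl chloride | CC(C)CC(=O)Cl | starting material
3 | lithium (4S)-4-benzyl-2-oxo-1,3-oxazolidin-3-ide | [Li]N1C(=O)OC[C@@H]1Cc1ccccc1 | intermediate (not isolated)
4 | (4S)-4-benzyl-3-(3-methylbutanoyl)-1,3-oxazolidin-2-one | CC(C)CC(=O)N1C(=O)OC[C@@H]1Cc1ccccc1 | intermediate
5 | tert-butyl bromoacetate | BrCC(=O)OC(C)(C)C | starting material
6 | sodium (Z)-enolate of 4 | CC(C)/C=C(\O[Na])N1C(=O)OC[C@@H]1Cc1ccccc1 | intermediate (not isolated)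
7 | tert-butyl (3S)-3-{[(4S)-4-benzyl-2-oxo-1,3-oxazolidin-3-yl]carbonyl}-4-methylpentanoate | CC(C)[C@@H](C(=O)N1C(=O)OC[C@@H]1Cc1ccccc1)CC(=O)OC(C)(C)C | intermediate
8 | tert-butyl (3S)-3-(hydroxymethyl)-4-methylpentanoate | CC(C)[C@@H](CO)CC(=O)OC(C)(C)C | intermediate
9 | tert-butyl (3S)-3-formyl-4-methylpentanoate | CC(C)[C@@H](C=O)CC(=O)OC(C)(C)C | intermediate
10 | 2,3-bis(phenylsulfonyl)prop-1-ene | C=C(CS(=O)(=O)c1ccccc1)S(=O)(=O)c1ccccc1 | starting material
11 | tert-butyl (3S)-4-oxo-6-(phenylsulfonyl)-3-(propan-2-yl)hept-6-enoate | CC(C)[C@@H](C(=O)CC(=C)S(=O)(=O)c1ccccc1)CC(=O)OC(C)(C)C | intermediate (not isolated)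
12 | tert-butyl 2-[(1S,4RS)-2,2-dimethyl-6-oxo-4-(phenylsulfonyl)cyclohexyl]acetate | O=C1CC(S(=O)(=O)c2ccccc2)CC(C)(C)[C@@H]1CC(=O)OC(C)(C)C | intermediate
13 | tert-butyl 2-[(1S,4RS)-2,2-dimethyl-6-methylidene-4-(phenylsulfonyl)cyclohexyl]acetate | C=C1CC(S(=O)(=O)c2ccccc2)CC(C)(C)[C@@H]1CC(=O)OC(C)(C)C | intermediate
14 | tert-butyl 2-[(1S)-2,2-dimethyl-6-methylidenecyclohexyl]acetate | C=C1CCCC(C)(C)[C@@H]1CC(=O)OC(C)(C)C | intermediate
15 | 2-[(1S)-2,2-dimethyl-6-methylidenecyclohexyl]ethan-1-ol | C=C1CCCC(C)(C)[C@@H]1CCO | intermediate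
16 | (2S)-2-(2-iodoethyl)-1,1-dimethyl-3-methylidenecyclohexane | C=C1CCCC(C)(C)[C@@H]1CCI | intermediate
17 | (2S)-2-(but-3-yn-1-yl)-1,1-dimethyl-3-methylidenecyclohexane | C=C1CCCC(C)(C)[C@@H]1CCC#C | intermediate
18 | {(1E)-4-[(1S)-2,2-dimethyl-6-methylidenecyclohexyl]-2-methylbut-1-en-1-yl}dimethylalane | C=C1CCCC(C)(C)[C@@H]1CC/C(C)=C/[Al](C)C | intermediate (not isolated)
19 | (2S)-2-[(3E)-4-iodo-3-methylbut-3-en-1-yl]-1,1-dimethyl-3-methylidenecyclohexane | C=C1CCCC(C)(C)[C@@H]1CC/C(C)=C/I | intermediate
20 | (+)-sclareolide, (3aR,5aS,9aS,9bR)-3a,6,6,9a-tetramethyldecahydronaphtho[2,1-b]furan-2(1H)-one | O=C1C[C@H]2[C@](C)(O1)CC[C@H]3C(C)(C)CCC[C@]23C | starting material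
21 | methyl 2-[(4aS,8aS)-2,5,5,8a-tetramethyl-3,4,4a,5,6,7,8,8a-octahydronaphthalen-1-yl]acetate | COC(=O)CC1=C(C)CC[C@H]2C(C)(C)CCC[C@]12C | intermediate
22 | 2-[(4aS,8aS)-2,5,5,8a-tetramethyl-3,4,4a,5,6,7,8,8a-octahydronaphthalen-1-yl]ethan-1-ol | OCCC1=C(C)CC[C@H]2C(C)(C)CCC[C@]12C | intermediate
23 | (4aS,8aS)-1-(2-iodoethyl)-2,5,5,8a-tetramethyl-3,4,4a,5,6,7,8,8a-octahydronaphthalene | ICCC1=C(C)CC[C@H]2C(C)(C)CCC[C@]12C | intermediate
24 | iodo{2-[(4aS,8aS)-2,5,5,8a-tetramethyl-3,4,4a,5,6,7,8,8a-octahydronaphthalen-1-yl]ethyl}zinc | I[Zn]CCC1=C(C)CC[C@H]2C(C)(C)CCC[C@]12C | intermediate (not isolated)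
25 | (4aS,8aS)-1-{(3E)-6-[(1S)-2,2-dimethyl-6-methylidenecyclohexyl]-4-methylhex-3-en-1-yl}-2,5,5,8a-tetramethyl-3,4,4a,5,6,7,8,8a-octahydronaphthalene | C=C1CCCC(C)(C)[C@@H]1CC/C(C)=C/CCC1=C(C)CC[C@H]2C(C)(C)CCC[C@]12C | target

**Step count and risks**

Total steps: 15. Longest linear sequence: 12 (steps 1–11, then step 15).

Steps most likely to fail:

1. Step 5 (proposed new method). The acyl radical may lose CO before it is trapped. A second intermolecular radical addition may outrun the 6-endo ring closure. Hydrogen abstraction at the hindered methine may be too slow. The fallback uses known chemistry only, sets out from 1 and returns at 14, so steps 5–7 are bypassed.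
   - N-acylation of 1 with 3-methylbut-2-enoyl chloride (n-BuLi) gives (4S)-4-benzyl-3-(3-methylbut-2-enoyl)-1,3-oxazolidin-2-one F1.
   - Sakurai conjugate allylation (allyltrimethylsilane, TiCl4) builds the quaternary carbon and gives (4S)-4-benzyl-3-(3,3-dimethylhex-5-enoyl)-1,3-oxazolidin-2-one F2.
   - Evans alkylation with 5 (NaN(SiMe3)2) gives tert-butyl (3S)-3-{[(4S)-4-benzyl-2-oxo-1,3-oxazolidin-3-yl]carbonyl}-4,4-dimethylhept-6-enoate F3.
   - LiSEt removes the auxiliary and gives the thioester tert-butyl (3S)-3-[(ethylsulfanyl)carbonyl]-4,4-dimethylhept-6-enoate F4.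
   - Me2CuLi gives the methyl ketone tert-butyl (3S)-3-acetyl-4,4-dimethylhept-6-enoate F5.
   - KN(SiMe3)2 and PhNTf2 give the terminal enol triflate tert-butyl (3S)-4,4-dimethyl-3-{1-[(trifluoromethanesulfonyl)oxy]ethenyl}hept-6-enoate F6.
   - 9-BBN hydroborates the terminal alkene to tert-butyl (3S)-7-(9-borabicyclo[3.3.1]nonan-9-yl)-4,4-dimethyl-3-{1-[(trifluoromethanesulfonyl)oxy]ethenyl}heptanoate F7, and intramolecular B-alkyl Suzuki coupling (PdCl2(dppf), AsPh3, Cs2CO3) closes the ring at the methylidene-bearing carbon to give 14.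

2. Step 12. The E1 elimination may not converge on the tetrasubstituted alkene, since the trisubstituted ring alkene and the exocyclic alkene compete, or the lactone may simply re-close. The fallback fixes the alkene position by sigmatropic transposition; it sets out from 20 and returns at 22.
   - i-Bu2AlH reduction of 20 gives the lactol (3aR,5aS,9aS,9bR)-3a,6,6,9a-tetramethyldodecahydronaphtho[2,1-b]furan-2-ol F8.
   - Alkoxy-radical β-fragmentation (PhI(OAc)2, I2, visible light) gives (1R,2R,4aS,8aS)-1-(iodomethyl)-2,5,5,8a-tetramethyldecahydronaphthalen-2-yl formate F9.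
   - Elimination with AgF in pyridine gives (2R,4aS,8aS)-2,5,5,8a-tetramethyl-1-methylidenedecahydronaphthalen-2-yl formate F10.
   - K2CO3 in MeOH gives the tertiary allylic alcohol (2R,4aS,8aS)-2,5,5,8a-tetramethyl-1-methylidenedecahydronaphthalen-2-ol F11.
   - KH and Bu3SnCH2I give tributyl({[(2R,4aS,8aS)-2,5,5,8a-tetramethyl-1-methylidenedecahydronaphthalen-2-yl]oxy}methyl)stannane F12.
   - Tin–lithium exchange with n-BuLi triggers a [2,3]-Wittig (Still) rearrangement that forms the C–CH2OH bond at the exocyclic carbon and moves the alkene into the tetrasubstituted position, giving 22.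

3. Step 6. β-Elimination of benzenesulfinate from the β-sulfonyl ketone, or Lewis-acid cleavage of the tert-butyl ester, may outrun methylenation of the hindered carbonyl. The fallback removes the leaving group before olefination; it sets out from 12 and returns at 14, so step 7 is bypassed.
   - Et3N in CH2Cl2 eliminates benzenesulfinic acid to give the enone tert-butyl 2-[(1S)-6,6-dimethyl-2-oxocyclohex-3-en-1-yl]acetate F13.
   - Hydrogenation (H2, Pd/C, EtOAc) gives tert-butyl 2-[(1S)-2,2-dimethyl-6-oxocyclohexyl]acetate F14.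
   - Wittig methylenation (Ph3PCH3Br, KN(SiMe3)2, toluene, 0 °C) gives 14.

Further compounds
F1 | step 5 | (4S)-4-benzyl-3-(3-methylbut-2-enoyl)-1,3-oxazolidin-2-one | CC(C)=CC(=O)N1C(=O)OC[C@@H]1Cc1ccccc1
F2 | step 5 | (4S)-4-benzyl-3-(3,3-dimethylhex-5-enoyl)-1,3-oxazolidin-2-one | C=CCC(C)(C)CC(=O)N1C(=O)OC[C@@H]1Cc1ccccc1
F3 | step 5 | tert-butyl (3S)-3-{[(4S)-4-benzyl-2-oxo-1,3-oxazolidin-3-yl]carbonyl}-4,4-dimethylhept-6-enoate | C=CCC(C)(C)[C@@H](C(=O)N1C(=O)OC[C@@H]1Cc1ccccc1)CC(=O)OC(C)(C)C
F4 | step 5 | tert-butyl (3S)-3-[(ethylsulfanyl)carbonyl]-4,4-dimethylhept-6-enoate | C=CCC(C)(C)[C@@H](C(=O)SCC)CC(=O)OC(C)(C)C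
F5 | step 5 | tert-butyl (3S)-3-acetyl-4,4-dimethylhept-6-enoate | C=CCC(C)(C)[C@@H](C(C)=O)CC(=O)OC(C)(C)C
F6 | step 5 | tert-butyl (3S)-4,4-dimethyl-3-{1-[(trifluoromethanesulfonyl)oxy]ethenyl}hept-6-enoate | C=CCC(C)(C)[C@@H](C(=C)OS(=O)(=O)C(F)(F)F)CC(=O)OC(C)(C)C
F7 | step 5 | tert-butyl (3S)-7-(9-borabicyclo[3.3.1]nonan-9-yl)-4,4-dimethyl-3-{1-[(trifluoromethanesulfonyl)oxy]ethenyl}heptanoate | B1(C2CCCC1CCC2)CCCC(C)(C)[C@@H](C(=C)OS(=O)(=O)C(F)(F)F)CC(=O)OC(C)(C)C
F8 | step 12 | (3aR,5aS,9aS,9bR)-3a,6,6,9a-tetramethyldodecahydronaphtho[2,1-b]furan-2-ol | OC1C[C@H]2[C@](C)(O1)CC[C@H]3C(C)(C)CCC[C@]23C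
F9 | step 12 | (1R,2R,4aS,8aS)-1-(iodomethyl)-2,5,5,8a-tetramethyldecahydronaphthalen-2-yl formate | IC[C@H]1[C@](C)(OC=O)CC[C@H]2C(C)(C)CCC[C@]12C
F10 | step 12 | (2R,4aS,8aS)-2,5,5,8a-tetramethyl-1-methylidenedecahydronaphthalen-2-yl formate | C=C1[C@](C)(OC=O)CC[C@H]2C(C)(C)CCC[C@]12C
F11 | step 12 | (2R,4aS,8aS)-2,5,5,8a-tetramethyl-1-methylidenedecahydronaphthalen-2-ol | C=C1[C@](C)(O)CC[C@H]2C(C)(C)CCC[C@]12C
F12 | step 12 | tributyl({[(2R,4aS,8aS)-2,5,5,8a-tetramethyl-1-methylidenedecahydronaphthalen-2-yl]oxy}methyl)stannane | C=C1[C@](C)(OC[Sn](CCCC)(CCCC)CCCC)CC[C@H]2C(C)(C)CCC[C@]12C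
F13 | step 6 | tert-butyl 2-[(1S)-6,6-dimethyl-2-oxocyclohex-3-en-1-yl]acetate | O=C1C=CCC(C)(C)[C@@H]1CC(=O)OC(C)(C)C
F14 | step 6 | tert-butyl 2-[(1S)-2,2-dimethyl-6-oxocyclohexyl]acetate | O=C1CCCC(C)(C)[C@@H]1CC(=O)OC(C)(C)C
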